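Assumption: (R)-2-methylbutanoic acid of high enantiomeric purity and 6-methylheptanal are taken as purchasable.

## Analysis of the target

The target (13) is a symmetric dimer of two 5,7-dihydroxy-2,2-dimethylchroman units. Each is a fully substituted benzene ring fused to a dihydropyran ring, and the two are joined C6 to C6' through one sp3 carbon that also carries a 5-methylhexyl chain (a 6-methylheptane-1,1-diyl bridge). Going round each benzene ring from the pyran oxygen, the substituents are O1 on C8a, a (2R)-2-methylbutanoyl group on C8, OH on C7, the bridge on C6, OH on C5 and the pyran CH2 (C4) on C4a. The only stereocentres are the two acyl α-carbons, both R. They are far apart and cannot control each other, and because the two halves are identical the bridge carbon is not a stereocentre. An S unit in either half would give a diastereomer, so both acyl groups must enter enantiopure and stay so. The sensitive points are the enolisable α-carbons next to the aryl ketones, the diarylmethine bridge between two electron-rich rings (it can ionise under strong acid or base and exchange rings), and the oxidisable, easily over-alkylated phloroglucinol cores. The difficulty is regiochemical, not stereochemical: C4a lies between two oxygens, the one on C5 and the one on C8a, and only the second, which is flanked by the C8 acyl group and is the less nucleophilic of the two, may sit in the pyran ring. The strategy rests on the chain C4–C3–C2 with its two methyl groups: attached to C4a it is a prenyl group, so the O1–C2 bond of each pyran can be made by protonating a prenyl alkene, provided the oxygen on C5 is kept out of the closure.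

## Retrosynthetic reasoning

13 back to 12. The last operation should only uncover functionality. The two O5 hydroxyls are therefore masked in 12 as silyl ethers and the O–Si bonds are cut with buffered fluoride, which touches neither the chromans, the bridge nor the ketones.

12 back to 10. Both O1–C2 bonds are cut. This is the natural place: C2 is tertiary, so the forward reaction is capture of a tertiary cation by a phenol, and the cut turns each pyran ring into a prenyl group on C4a. The forward step has to protonate two alkenes in 10 and close two rings, passing through the half-closed compound 11, and it must do so through the acyl-flanked oxygen only. In 10 the competing oxygen on C5 already carries the silyl group, so the choice is made by the substrate and not by the conditions.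

10 back to 9. The two O–Si bonds are cut to give the hexaphenol 9. The forward silylation has to pick one hydroxyl out of three on each ring. The hydroxyl para to the ketone is the most acidic (a vinylogous carboxylic acid) and the only one that cannot chelate the carbonyl, and this difference is what the step uses.

9 back to 6 and 7. The two aryl–CH bonds at the bridge carbon are cut together, which halves the molecule and reveals the aldehyde 7 as a one-carbon linchpin between two molecules of 6. Cutting here and not earlier means each molecule of 6 has exactly one free ring carbon, so the condensation can neither choose a wrong position nor grow past the dimer. The forward reaction runs through the ortho-quinone methide 8 and must be done without strong acid, because the prenyl groups are already in place.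

6 back to 4 and 5. The C4a–C4 bond is cut to the acylphloroglucinol 4 and prenyl bromide 5. The two free ring carbons of 4 are equivalent, so only the degree of alkylation has to be controlled.

4 back to 2 and 3, and 2 back to 1. The aryl–acyl bond is cut to phloroglucinol 3 and the acid chloride 2, made from the chiral-pool acid 1. All three ring carbons of 3 are equivalent, and the stereocentre is bought instead of made. The acylation is placed first so that the one step that exposes the α-carbon to a strong Lewis acid is run on the simplest and cheapest intermediate.

## Alternatives that were turned down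

Alternative 1: The pyran oxygen is fixed from the start as a lactone. The disconnection cuts the four C2–CH3 bonds and both O1–C2 bonds. In the forward key step the bridged tetra-O-benzyl bis(dihydrocoumarin) A1 takes up MeMgBr twice at each lactone carbonyl, and acid then closes each tertiary carbinol onto the phenol it has just released, giving the bis(2,2-dimethylchroman) A2.
- For: the ring oxygen is identified by the lactone before any hydroxyl has to be told from another, and with the other oxygens benzylated the closure has no choice. On pyran regiochemistry this is stronger than the chosen route, which depends on a selective silylation.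
- Against: A2 carries no acyl groups. Both would have to be put on C8 and C8' with 2 at the very end, on crowded rings whose benzyl ethers and bridge do not tolerate the Lewis acids that a Friedel–Crafts acylation needs. The α-carbon would also meet those conditions twice on the most valuable material.
- Against: the dihydrocoumarin monomer has two free ring carbons (C6 and C8) of similar reactivity, so the bridging step has a regiochemical problem of its own.
- Comparison: counting lactone formation, bridging, benzylation, Grignard addition and closure, twofold acylation and hydrogenolysis, it is no shorter. The chosen route has a single early acylation and makes no carbon–carbon bond on a hexasubstituted ring late in the sequence.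

Alternative 2: The two C(=O)–Cα bonds are disconnected and the stereocentres are made by catalysis. In the forward key step the 8,8'-dialdehyde A3 adds each formyl C–H across buta-1,3-diene at the internal carbon under [Rh(cod)2]BF4 and a chiral bisphosphine, giving the bis(2-methylbut-3-enoyl) compound A4. Hydrogenation of the two vinyl groups would follow.
- For: the hydroxyl next to each formyl group is the chelating handle that makes salicylaldehydes the best substrates for intermolecular hydroacylation. Either enantiomeric series is open by choice of ligand, which is an advantage over a chiral-pool acid whose R form is the less common one.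
- Against: two independent catalytic events must both be highly selective in enantiofacial sense and in branched against linear addition, and any shortfall appears as the (R,S) diastereomer.
- Against: the α-hydrogen of A4 is both allylic and α to a ketone, so migration of the alkene into conjugation, which a rhodium hydride promotes, would erase the new centre.
- Against: A3 has six free phenols and hindered formyl groups, and making it already requires the whole pyran-regiochemistry problem to be solved, plus a twofold formylation.
- Comparison: it adds steps to the chosen route without replacing any. The chosen route gives up the catalytic stereocontrol and gets the stereocentres from a purchased acid through one ordinary bond-forming step.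

Alternative 3: The C4–C4a bond is disconnected and the pyran oxygen is marked by an ether. In the forward key step, heating the bis(1,1-dimethylpropargyl) ether A5 sets off on each ring a [3,3] shift to the one free ortho carbon, a 1,5-hydrogen shift and an oxa-6π ring closure, giving the bis-chromene A6. A final hydrogenation would saturate C3–C4 and remove the benzyl groups in one operation.
- For: the conditions are neutral and thermal, so the bridge and the α-carbons never see acid, and the ring oxygen is decided by where the ether sits. On these two points it is at least as good as the chosen route, and the last step does two jobs.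
- Against: the tertiary propargyl ether has to be placed on the most hindered and least nucleophilic oxygen of the ring, the chelated one on C8a. At the same time the other acyl-flanked hydroxyl (on C7) must stay free and the one on C5 must be benzylated. That is a three-way differentiation of the oxygens, with no handle to tell the two acyl-flanked ones apart.
- Against: tertiary propargylation of chelated, doubly ortho-substituted phenols is poor, and the product is at the chromene oxidation level.
- Comparison: the chosen route needs only one oxygen per ring to be singled out, uses the cheapest possible C5 reagent, and reaches the correct oxidation level directly.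

Key step: step 6

## Route

Step 1
Reactants: 1 (R)-2-methylbutanoic acid
Product: 2 (R)-2-methylbutanoyl chloride
Conditions: (COCl)2 (1.2 equiv), DMF (cat.), CH2Cl2, 0 °C to rt; volatiles removed, used crude
Reagents that add atoms: oxalyl chloride, ClC(=O)C(=O)Cl
Why: Acid chloride formation through the chloroiminium (Vilsmeier-type) activation; no base is present, so the ketene pathway that could racemise the α-carbon is closed, and the R centre is the one bought with 1.

Step 2
Reactants: 2 (R)-2-methylbutanoyl chloride; 3 phloroglucinol (benzene-1,3,5-triol)
Product: 4 (2R)-2-methyl-1-(2,4,6-trihydroxyphenyl)butan-1-one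
Conditions: AlCl3 (3.5 equiv), CH2Cl2/PhNO2, 0 °C to rt; then ice, aq. HCl
Reagents that add atoms: none
Why: Friedel–Crafts acylation; the three ring carbons of 3 are equivalent and the first acyl group deactivates the ring against a second, while the low temperature and the chelated aluminium complex of the product are meant to keep the α-carbon from enolising.

Step 3
Reactants: 4 (2R)-2-methyl-1-(2,4,6-trihydroxyphenyl)butan-1-one; 5 prenyl bromide (1-bromo-3-methylbut-2-ene)
Product: 6 (2R)-2-methyl-1-[2,4,6-trihydroxy-3-(3-methylbut-2-en-1-yl)phenyl]butan-1-one
Conditions: DBU (1.0 equiv), 5 (0.9 equiv), THF, 0 °C to rt; unreacted 4 recovered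
Reagents that add atoms: none
Why: C-alkylation of the ambident acylphloroglucinolate with an allylic bromide; the two free ring carbons are equivalent, the halide is kept limiting to hold back a second alkylation, and the ring anion is a vinylogous carboxylate, so the α-carbon is not deprotonated.

Step 4
Reactants: 6 (2R)-2-methyl-1-[2,4,6-trihydroxy-3-(3-methylbut-2-en-1-yl)phenyl]butan-1-one (2.1 equiv); 7 6-methylheptanal
Product: 9 1,1'-[(6-methylheptane-1,1-diyl)bis[2,4,6-trihydroxy-5-(3-methylbut-2-en-1-yl)benzene-3,1-diyl]]bis[(2R)-2-methylbutan-1-one], via ortho-quinone methide 8 (not isolated)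
Conditions: pyrrolidine (0.2 equiv), AcOH (0.2 equiv), EtOH, rt to 40 °C
Reagents that add atoms: none
Why: Knoevenagel-type condensation of the aldehyde at the single free ring carbon of 6 gives 8, and a second molecule of 6 adds to it through its own single free carbon (Michael addition of a phloroglucinol to an ortho-quinone methide); the medium is only weakly acidic, so the prenyl groups stay open, and with both acyl centres R the bridge carbon is not a stereocentre, so one compound should form.

Step 5
Reactants: 9 1,1'-[(6-methylheptane-1,1-diyl)bis[2,4,6-trihydroxy-5-(3-methylbut-2-en-1-yl)benzene-3,1-diyl]]bis[(2R)-2-methylbutan-1-one]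
Product: 10 1,1'-[(6-methylheptane-1,1-diyl)bis[4-(tert-butyldimethylsilyloxy)-2,6-dihydroxy-5-(3-methylbut-2-en-1-yl)benzene-3,1-diyl]]bis[(2R)-2-methylbutan-1-one]
Conditions: TBSCl (2.2 equiv), imidazole (4.5 equiv), DMF, 0 °C to rt
Reagents that add atoms: tert-butyldimethylsilyl chloride (TBSCl), CC(C)(C)[Si](C)(C)Cl
Why: Silylation of a phenol under mild base; on each ring the hydroxyl para to the ketone is the most acidic and the only one that cannot chelate the carbonyl, so its phenoxide forms first and takes the silyl group, and with one equivalent per ring the two acyl-flanked hydroxyls should stay free.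

Step 6
Reactants: 10 1,1'-[(6-methylheptane-1,1-diyl)bis[4-(tert-butyldimethylsilyloxy)-2,6-dihydroxy-5-(3-methylbut-2-en-1-yl)benzene-3,1-diyl]]bis[(2R)-2-methylbutan-1-one]
Product: 12 1,1'-[(6-methylheptane-1,1-diyl)bis[5-(tert-butyldimethylsilyloxy)-7-hydroxy-2,2-dimethyl-3,4-dihydro-2H-chromene-6,8-diyl]]bis[(2R)-2-methylbutan-1-one], via mono-chroman 11 (not isolated)
Conditions: Bi(OTf)3 (10 mol %), dry CH2Cl2, 0 °C to rt
Reagents that add atoms: none
Why: Bi(OTf)3, or the triflic acid it releases, protonates each trisubstituted prenyl alkene at C3 to give the tertiary cation at C2, and the only free hydroxyl next to that side chain, the one on C8a, captures it; loss of the proton regenerates the acid. The closest known reaction type is the acid-catalysed intramolecular hydroalkoxylation of ortho-prenylphenols to 2,2-dimethylchromans. Each pyran ring closes in a 6-endo-trig mode with respect to the alkene (Markovnikov), the 5-exo mode being excluded because it would need a secondary cation. No stereocentre is created, since C2 carries two methyl groups; the bridge carbon is a stereocentre only in the half-closed intermediate 11, and its two epimers converge on 12. The selectivity the step needs is closure through the oxygen on C8a and not through the more electron-rich oxygen on C5, and the silyl ether on O5 secures it. The C8 carbonyl can take its hydrogen bond from the hydroxyl on C7 instead, which frees the C8a hydroxyl to act as the nucleophile. A catalytic amount of acid in a dry, non-nucleophilic solvent should leave the aryl silyl ethers (more acid-resistant than alkyl silyl ethers), the diarylmethine bridge and the two R α-carbons untouched.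

Step 7
Reactants: 12 1,1'-[(6-methylheptane-1,1-diyl)bis[5-(tert-butyldimethylsilyloxy)-7-hydroxy-2,2-dimethyl-3,4-dihydro-2H-chromene-6,8-diyl]]bis[(2R)-2-methylbutan-1-one]
Product: 13 1,1'-[(6-methylheptane-1,1-diyl)bis(5,7-dihydroxy-2,2-dimethyl-3,4-dihydro-2H-chromene-6,8-diyl)]bis[(2R)-2-methylbutan-1-one]
Conditions: HF·pyridine, THF/pyridine, 0 °C to rt
Reagents that add atoms: none
Why: Fluoride-driven cleavage of aryl silyl ethers, driven by the strength of the Si–F bond; the buffered, weakly acidic medium avoids the phenoxide and enolate chemistry that could disturb the bridge or the α-carbons.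

## Compound list

1 | (R)-2-methylbutanoic acid | CC[C@@H](C)C(=O)O | starting material
2 | (R)-2-methylbutanoyl chloride | CC[C@@H](C)C(=O)Cl | intermediate
3 | phloroglucinol (benzene-1,3,5-triol) | Oc1cc(O)cc(O)c1 | starting material
4 | (2R)-2-methyl-1-(2,4,6-trihydroxyphenyl)butan-1-one | CC[C@@H](C)C(=O)c1c(O)cc(O)cc1O | intermediate
5 | prenyl bromide (1-bromo-3-methylbut-2-ene) | CC(C)=CCBr | starting material
6 | (2R)-2-methyl-1-[2,4,6-trihydroxy-3-(3-methylbut-2-en-1-yl)phenyl]butan-1-one | CC[C@@H](C)C(=O)c1c(O)cc(O)c(CC=C(C)C)c1O | intermediate
7 | 6-methylheptanal | CC(C)CCCCC=O | starting material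
8 | ortho-quinone methide, (2R)-1-[2,4-dihydroxy-5-(6-methylheptylidene)-3-(3-methylbut-2-en-1-yl)-6-oxocyclohexa-1,3-dien-1-yl]-2-methylbutan-1-one, alkene geometry not defined, not isolated | CC[C@@H](C)C(=O)C1=C(O)C(CC=C(C)C)=C(O)C(=CCCCCC(C)C)C1=O | intermediate
9 | 1,1'-[(6-methylheptane-1,1-diyl)bis[2,4,6-trihydroxy-5-(3-methylbut-2-en-1-yl)benzene-3,1-diyl]]bis[(2R)-2-methylbutan-1-one] | CC[C@@H](C)C(=O)c1c(O)c(CC=C(C)C)c(O)c(C(CCCCC(C)C)c2c(O)c(CC=C(C)C)c(O)c(C(=O)[C@H](C)CC)c2O)c1O | intermediate
10 | 1,1'-[(6-methylheptane-1,1-diyl)bis[4-(tert-butyldimethylsilyloxy)-2,6-dihydroxy-5-(3-methylbut-2-en-1-yl)benzene-3,1-diyl]]bis[(2R)-2-methylbutan-1-one] | CC[C@@H](C)C(=O)c1c(O)c(CC=C(C)C)c(O[Si](C)(C)C(C)(C)C)c(C(CCCCC(C)C)c2c(O[Si](C)(C)C(C)(C)C)c(CC=C(C)C)c(O)c(C(=O)[C@H](C)CC)c2O)c1O | intermediate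
11 | mono-chroman: one ring of 10 closed to the 5-silyloxy-7-hydroxy-2,2-dimethylchroman, the other still carrying its prenyl group; both epimers at the bridge carbon; not isolated | CC[C@@H](C)C(=O)c1c(O)c(C(CCCCC(C)C)c2c(O[Si](C)(C)C(C)(C)C)c(CC=C(C)C)c(O)c(C(=O)[C@H](C)CC)c2O)c(O[Si](C)(C)C(C)(C)C)c2c1OC(C)(C)CC2 | intermediate
12 | 1,1'-[(6-methylheptane-1,1-diyl)bis[5-(tert-butyldimethylsilyloxy)-7-hydroxy-2,2-dimethyl-3,4-dihydro-2H-chromene-6,8-diyl]]bis[(2R)-2-methylbutan-1-one] | CC[C@@H](C)C(=O)c1c(O)c(C(CCCCC(C)C)c2c(O[Si](C)(C)C(C)(C)C)c3c(c(C(=O)[C@H](C)CC)c2O)OC(C)(C)CC3)c(O[Si](C)(C)C(C)(C)C)c2c1OC(C)(C)CC2 | intermediate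
13 | 1,1'-[(6-methylheptane-1,1-diyl)bis(5,7-dihydroxy-2,2-dimethyl-3,4-dihydro-2H-chromene-6,8-diyl)]bis[(2R)-2-methylbutan-1-one] | CC[C@@H](C)C(=O)c1c(O)c(C(CCCCC(C)C)c2c(O)c3c(c(C(=O)[C@H](C)CC)c2O)OC(C)(C)CC3)c(O)c2c1OC(C)(C)CC2 | target

## Step count and least certain steps

Total step count: 7. Longest linear sequence: 7 steps, from 1 to 13; 3, 5 and 7 enter as purchased materials.

Key step (step 6). The most likely failure is loss or transfer of a silyl group under the triflic acid set free from the catalyst, after which the uncovered oxygen on C5 would close the ring and give the isomeric pyran. The second concern is acid-induced ionisation of the electron-rich diarylmethine bridge, which would cleave or scramble the dimer. The third is a sluggish second closure in the crowded half-closed intermediate, which would invite longer exposure and α-epimerisation. The fallback replaces protonation by selenium activation. From 10, N-(phenylselanyl)phthalimide with catalytic camphorsulfonic acid in CH2Cl2 at 0 °C should give the twofold selenoetherification product, the bis(3-phenylselanyl)chroman F1, by opening of each seleniranium ion at the tertiary carbon by the same C8a hydroxyl. Radical reduction with Bu3SnH and AIBN in toluene at 90 °C then removes both selenium groups and rejoins the route at 12.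

Silylation (step 5). All three hydroxyls of each ring in 9 are flanked on both sides, and the para one sits between the prenyl group and the bulky bridge. Silylation there may be slow enough that the unchelated acyl-flanked hydroxyl competes, which would give mixtures of regioisomeric bis-silyl ethers. The fallback moves the silylation to the monomer, where the para hydroxyl has an unsubstituted neighbour. From 6, TBSCl and imidazole should give the 4-O-silyl monomer F2. Two molecules of F2 are then bridged with 7 under the pyrrolidine/AcOH catalysis of step 4, run in CH2Cl2 to spare the aryl silyl ether, through the hydroxyl that remains next to the free ring carbon; this rejoins the route at 10.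

Bridging (step 4). Both partners are pentasubstituted rings, so the addition to 8 may be slow. In that case 8 can tautomerise to the alkenylphenol, add a phenol oxygen reversibly, or dimerise with itself, and any attempt to push the reaction with stronger acid would close the prenyl groups prematurely and without regiocontrol. The fallback inverts the order of bridging and prenylation. From 4, used in excess over 7 with catalytic p-toluenesulfonic acid in EtOH (no acid-sensitive alkene is present yet), the unprenylated dimer F3 is formed. Twofold C-prenylation of the single free carbon of each ring with 5 and DBU in THF then rejoins the route at 9.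

Acylation (step 2). The acylium–AlCl3 complex or the aluminium chelate of the product can enolise, which would lower the enantiomeric purity. Because two acyl units are later combined, any S content would appear in the dimer as the (R,S) diastereomer, which would be hard to remove. The fallback avoids acylium chemistry altogether. From 2, N,O-dimethylhydroxylamine hydrochloride and pyridine give the Weinreb amide F4. From 3, chloromethyl methyl ether and i-Pr2NEt give the tris(methoxymethyl) ether F5. F5 is lithiated between two of its ether groups with n-BuLi in THF at 0 °C and the aryllithium is added to F4 at −78 °C, giving the protected ketone F6. Removal of the three acetal groups with HCl in MeOH at rt rejoins the route at 4.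

Prenylation (step 3). The ambident anion can alkylate a second time at the remaining ring carbon, alkylate geminally with loss of aromaticity, or react at oxygen. The fallback delivers the prenyl group by rearrangement instead of by direct alkylation. From 4, methyl 2-methylbut-3-en-2-yl carbonate with catalytic Pd(PPh3)4 (zerovalent palladium) in THF at 0 °C should give the tertiary allyl ether F7 on the most acidic, para oxygen. Heating F7 in toluene at 100 °C brings about the aromatic Claisen rearrangement to the adjacent free carbon and rejoins the route at 6. An ether formed on one of the other oxygens would rearrange to the same compound, because the two free ring carbons are equivalent.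

## Further compounds

F1 | step 6 | 1,1'-[(6-methylheptane-1,1-diyl)bis[5-(tert-butyldimethylsilyloxy)-7-hydroxy-2,2-dimethyl-3-(phenylselanyl)-3,4-dihydro-2H-chromene-6,8-diyl]]bis[(2R)-2-methylbutan-1-one], mixture of epimers at C3 and C3' | CC[C@@H](C)C(=O)c1c(O)c(C(CCCCC(C)C)c2c(O[Si](C)(C)C(C)(C)C)c3c(c(C(=O)[C@H](C)CC)c2O)OC(C)(C)C([Se]c2ccccc2)C3)c(O[Si](C)(C)C(C)(C)C)c2c1OC(C)(C)C([Se]c1ccccc1)C2
F2 | step 5 | (2R)-1-[4-(tert-butyldimethylsilyloxy)-2,6-dihydroxy-3-(3-methylbut-2-en-1-yl)phenyl]-2-methylbutan-1-one | CC[C@@H](C)C(=O)c1c(O)c(CC=C(C)C)c(O[Si](C)(C)C(C)(C)C)cc1O
F3 | step 4 | 1,1'-[(6-methylheptane-1,1-diyl)bis(2,4,6-trihydroxybenzene-3,1-diyl)]bis[(2R)-2-methylbutan-1-one] | CC[C@@H](C)C(=O)c1c(O)cc(O)c(C(CCCCC(C)C)c2c(O)cc(O)c(C(=O)[C@H](C)CC)c2O)c1O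
F4 | step 2 | (2R)-N-methoxy-N,2-dimethylbutanamide | CC[C@@H](C)C(=O)N(C)OC
F5 | step 2 | 1,3,5-tris(methoxymethoxy)benzene | COCOc1cc(OCOC)cc(OCOC)c1
F6 | step 2 | (2R)-2-methyl-1-[2,4,6-tris(methoxymethoxy)phenyl]butan-1-one | CC[C@@H](C)C(=O)c1c(OCOC)cc(OCOC)cc1OCOC
F7 | step 3 | (2R)-1-[2,6-dihydroxy-4-[(2-methylbut-3-en-2-yl)oxy]phenyl]-2-methylbutan-1-one | CC[C@@H](C)C(=O)c1c(O)cc(OC(C)(C)C=C)cc1O
A1 | alternative 1 | 6,6'-(6-methylheptane-1,1-diyl)bis[5,7-bis(benzyloxy)chroman-2-one] | CC(C)CCCCC(c1c(OCc2ccccc2)cc2OC(=O)CCc2c1OCc1ccccc1)c1c(OCc2ccccc2)cc2OC(=O)CCc2c1OCc1ccccc1
A2 | alternative 1 | 6,6'-(6-methylheptane-1,1-diyl)bis[5,7-bis(benzyloxy)-2,2-dimethylchroman] | CC(C)CCCCC(c1c(OCc2ccccc2)cc2OC(C)(C)CCc2c1OCc1ccccc1)c1c(OCc2ccccc2)cc2OC(C)(C)CCc2c1OCc1ccccc1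
A3 | alternative 2 | 6,6'-(6-methylheptane-1,1-diyl)bis(5,7-dihydroxy-2,2-dimethylchroman-8-carbaldehyde) | O=Cc1c(O)c(C(CCCCC(C)C)c2c(O)c3c(c(C=O)c2O)OC(C)(C)CC3)c(O)c2c1OC(C)(C)CC2
A4 | alternative 2 | 1,1'-[(6-methylheptane-1,1-diyl)bis(5,7-dihydroxy-2,2-dimethylchroman-6,8-diyl)]bis[(2R)-2-methylbut-3-en-1-one] | C=C[C@@H](C)C(=O)c1c(O)c(C(CCCCC(C)C)c2c(O)c3c(c(C(=O)[C@H](C)C=C)c2O)OC(C)(C)CC3)c(O)c2c1OC(C)(C)CC2
A5 | alternative 3 | 1,1'-[(6-methylheptane-1,1-diyl)bis[4-(benzyloxy)-2-hydroxy-6-[(2-methylbut-3-yn-2-yl)oxy]benzene-3,1-diyl]]bis[(2R)-2-methylbutan-1-one] | CC[C@@H](C)C(=O)c1c(O)c(C(CCCCC(C)C)c2c(OCc3ccccc3)cc(OC(C)(C)C#C)c(C(=O)[C@H](C)CC)c2O)c(OCc2ccccc2)cc1OC(C)(C)C#C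
A6 | alternative 3 | 1,1'-[(6-methylheptane-1,1-diyl)bis[5-(benzyloxy)-7-hydroxy-2,2-dimethyl-2H-chromene-6,8-diyl]]bis[(2R)-2-methylbutan-1-one] | CC[C@@H](C)C(=O)c1c(O)c(C(CCCCC(C)C)c2c(OCc3ccccc3)c3c(c(C(=O)[C@H](C)CC)c2O)OC(C)(C)C=C3)c(OCc2ccccc2)c2c1OC(C)(C)C=C2
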